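**Strategy.** Ring A of the decalin (C1–C2–C3–C4–C5–C10, labdane numbering) is opened at the two bonds that flank the ring fusion, C1–C10 and C4–C5. Each ends at a quaternary carbon (C10 with its methyl, C4 with the gem-dimethyl). One Lewis-acid-promoted Diels–Alder reaction makes both: the 2-silyloxydiene from mesityl oxide (C1–C4 with both methyls) adds across C5=C10 of an enantiopure ring-B 3-methylcyclohexenone that already carries the C8 ester and a C9 vinyl group. The activating C6 ketone later becomes the C6=C7 alkene, the C2 oxygen is removed, and the vinyl group takes up the side chain by B-alkyl Suzuki coupling.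

Key step: step 6

Remarks.
- Locants C1–C17 in the text follow labdane numbering (ring A: C1–C5 and C10; ring B: C5–C10; C11–C16 side chain; C17 the ester carbon on C8). Systematic names use their own locants.
- Assumption: the R-configured oxazaborolidinium catalyst of step 2 is taken to expose the dienophile face predicted by the formyl C–H···O binding model for aldehyde-bound enals; if the sense were opposite, the mirror-image catalyst would be used.

Step 1
Reactants: 1 (E)-pent-3-en-2-one
Product: 2 triisopropyl{[(3E)-penta-1,3-dien-2-yl]oxy}silane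
Conditions: TIPSOTf (1.1 equiv), Et3N (1.5 equiv), Et2O, 0 °C to rt
Reagents that add atoms: triisopropylsilyl trifluoromethanesulfonate, CC(C)[Si](C(C)C)(C(C)C)OS(=O)(=O)C(F)(F)F
Why: Soft enolisation of the methyl ketone (silyl triflate and amine) should give the cross-conjugated 2-silyloxydiene with the E alkene untouched.

Step 2
Reactants: 2 triisopropyl{[(3E)-penta-1,3-dien-2-yl]oxy}silane; 3 methyl (E)-4-oxobut-2-enoate
Product: 4 methyl (1S,5S,6S)-6-formyl-5-methyl-3-[(triisopropylsilyl)oxy]cyclohex-3-ene-1-carboxylate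
Conditions: (R)-1-(2-methylphenyl)-3,3-diphenyltetrahydro-1H,3H-pyrrolo[1,2-c][1,3,2]oxazaborole (20 mol %), Tf2NH (16 mol %), CH2Cl2, −78 °C
Reagents that add atoms: none
Why: Catalytic enantioselective Diels–Alder reaction (cationic oxazaborolidine): the catalyst binds the formyl group, so the diene CH2 terminus bonds to the carbon β to it (the ester-bearing C8) and the methyl-bearing terminus to C9; the E dienophile fixes the trans ester/formyl relation, the shielded face of the bound enal sets the absolute configuration at C8 and C9, and the endo-derived C10 methyl centre is erased in step 4.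

Step 3
Reactants: 4 methyl (1S,5S,6S)-6-formyl-5-methyl-3-[(triisopropylsilyl)oxy]cyclohex-3-ene-1-carboxylate
Product: 5 methyl (1S,5R,6S)-6-ethenyl-5-methyl-3-[(triisopropylsilyl)oxy]cyclohex-3-ene-1-carboxylate
Conditions: Ph3PCH3Br (1.3 equiv), KOtBu (1.25 equiv), THF, 0 °C; then 4, −78 to 0 °C
Reagents that add atoms: methyltriphenylphosphonium bromide, C[P+](c1ccccc1)(c1ccccc1)c1ccccc1.[Br-]
Why: Wittig methylenation should convert only the aldehyde (ester and silyl enol ether are inert to the ylide at low temperature) and leaves the already favoured trans arrangement at C8/C9.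

Step 4
Reactants: 5 methyl (1S,5R,6S)-6-ethenyl-5-methyl-3-[(triisopropylsilyl)oxy]cyclohex-3-ene-1-carboxylate
Product: 6 methyl (1S,2R)-2-ethenyl-3-methyl-5-oxocyclohex-3-ene-1-carboxylate
Conditions: Pd(OAc)2 (10 mol %), O2 (1 atm), DMSO, 45 °C
Reagents that add atoms: none
Why: Saegusa–Ito oxidation of the regiodefined silyl enol ether: the palladium enolate at C5 has a β-hydrogen only on C10, so the C5=C10 enone forms and the C10 stereocentre of any diastereomer converges.

Step 5
Reactants: 7 mesityl oxide (4-methylpent-3-en-2-one)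
Product: 8 tert-butyl(dimethyl)[(4-methylpenta-1,3-dien-2-yl)oxy]silane
Conditions: TBSOTf (1.1 equiv), Et3N (1.5 equiv), Et2O, 0 °C
Reagents that add atoms: tert-butyldimethylsilyl trifluoromethanesulfonate, CC(C)(C)[Si](C)(C)OS(=O)(=O)C(F)(F)F
Why: Soft enolisation at the acetyl methyl group should give the cross-conjugated 2-silyloxydiene that carries the future C4 gem-dimethyl terminus.

Step 6
Reactants: 6 methyl (1S,2R)-2-ethenyl-3-methyl-5-oxocyclohex-3-ene-1-carboxylate; 8 tert-butyl(dimethyl)[(4-methylpenta-1,3-dien-2-yl)oxy]silane (2.5 equiv)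
Product: 10 methyl (1R,2S,4aS,8aS)-1-ethenyl-5,5,8a-trimethyl-4,7-dioxodecahydronaphthalene-2-carboxylate (cis-fused diketone), via silyl enol ether cycloadduct 9 (not isolated)
Conditions: AlBr3/AlMe3 (10:1, 40 mol % Al), toluene/CH2Br2, −20 to 0 °C; then 1 M HCl, THF, rt
Reagents that add atoms: none
Why: Lewis-acid-promoted Diels–Alder reaction: the aluminium Lewis acid binds the C6 carbonyl of 6, the nucleophilic CH2 terminus of the 2-silyloxydiene (C1) bonds to the enone β-carbon C10 and the CMe2 terminus (C4) to the α-carbon C5 in a highly asynchronous (Mukaiyama–Michael-like) [4+2] event, leaving the C2=C3 silyl enol ether 9, which aqueous acid hydrolyses to the C2 ketone. The closest known reaction type is the mixed-Lewis-acid (AlBr3/AlMe3) Diels–Alder reaction of hindered 2-silyloxydienes with β-substituted cyclohexenones, which builds quaternary carbons of this kind. Ring A is closed by intermolecular [4+2] cycloaddition across C5=C10, both bonds coming from one diene and one dienophile. C10 is set by approach of the diene anti to the neighbouring C9 vinyl group, held pseudo-axial by allylic strain against the C10 methyl, so the methyl ends cis to the vinyl; C5 follows from suprafacial addition (cis ring fusion) and is corrected in step 8 through the adjacent ketone. The step needs regioselectivity (C1 to C10, not C4 to C10), conjugate over carbonyl addition, and face selectivity: the 2-silyloxy group makes C1 the nucleophilic end and C10 is the β-carbon, an orientation that also keeps the two new quaternary carbons 1,3 to each other, while AlMe3 scavenges protic acid that would destroy the diene.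

Step 7
Reactants: 10 methyl (1R,2S,4aS,8aS)-1-ethenyl-5,5,8a-trimethyl-4,7-dioxodecahydronaphthalene-2-carboxylate
Product: 12 methyl (1R,2S,4aS,8aS)-1-ethenyl-5,5,8a-trimethyl-4-oxodecahydronaphthalene-2-carboxylate (cis-fused ketone), via tosylhydrazone 11 (not isolated)
Conditions: TsNHNH2 (1.05 equiv), EtOH, rt; evaporate; catecholborane (2 equiv), CHCl3, 0 °C; then NaOAc·3H2O, reflux
Reagents that add atoms: none
Why: Reductive deoxygenation through the tosylhydrazone (Kabalka variant of the Caglioti reaction): the C2 ketone between two methylene groups should condense, whereas the C6 ketone next to C5 (wedged between two quaternary carbons) should not, and catecholborane at 0 °C reduces only the C=N bond, sparing ester, vinyl group and C6 ketone.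

Step 8
Reactants: 12 methyl (1R,2S,4aS,8aS)-1-ethenyl-5,5,8a-trimethyl-4-oxodecahydronaphthalene-2-carboxylate
Product: 13 methyl (1R,2S,4aR,8aS)-1-ethenyl-5,5,8a-trimethyl-4-oxodecahydronaphthalene-2-carboxylate (trans-fused ketone)
Conditions: NaOMe (0.3 equiv), MeOH, rt to 40 °C
Reagents that add atoms: none
Why: Base-mediated epimerisation at C5 through the C6 enolate should funnel the cis adduct to the more stable trans-decalone (thermodynamic control, as in 10-methyl-6-oxo steroids), and C8, which can also equilibrate, stays equatorial and trans to the C9 vinyl group.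

Step 9
Reactants: 13 methyl (1R,2S,4aR,8aS)-1-ethenyl-5,5,8a-trimethyl-4-oxodecahydronaphthalene-2-carboxylate
Product: 14 methyl (1R,2R,4aR,8aS)-1-ethenyl-5,5,8a-trimethyl-4-{[(trifluoromethyl)sulfonyl]oxy}-1,2,4a,5,6,7,8,8a-octahydronaphthalene-2-carboxylate
Conditions: KHMDS (1.05 equiv), THF, −78 °C; PhNTf2 (1.1 equiv), −78 to 0 °C
Reagents that add atoms: N-phenylbis(trifluoromethanesulfonimide), O=S(=O)(N(c1ccccc1)S(=O)(=O)C(F)(F)F)C(F)(F)F
Why: Kinetic enolisation and O-triflation: the C7 methylene is deprotonated in preference to the buried C5 methine and to the less acidic ester α-hydrogen, which places the enol triflate at C6=C7.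

Step 10
Reactants: 14 methyl (1R,2R,4aR,8aS)-1-ethenyl-5,5,8a-trimethyl-4-{[(trifluoromethyl)sulfonyl]oxy}-1,2,4a,5,6,7,8,8a-octahydronaphthalene-2-carboxylate
Product: 15 methyl (1R,2S,4aR,8aS)-1-ethenyl-5,5,8a-trimethyl-1,2,4a,5,6,7,8,8a-octahydronaphthalene-2-carboxylate
Conditions: Pd(OAc)2 (5 mol %), PPh3 (10 mol %), Bu3N (3 equiv), HCO2H (2 equiv), DMF, 60 °C
Reagents that add atoms: none
Why: Palladium-catalysed formate reduction of the enol triflate should replace OTf by hydrogen under nearly neutral conditions, giving the C6=C7 alkene without touching the C8 stereocentre or the vinyl group.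

Step 11
Reactants: 16 methyl 4-hydroxybut-2-ynoate
Product: 17 methyl (Z)-4-hydroxy-3-iodobut-2-enoate
Conditions: NaI (1.5 equiv), AcOH, 70 °C
Reagents that add atoms: sodium iodide, [Na+].[I-]
Why: Conjugate hydroiodination of the ynoate proceeds by anti addition, so iodine ends cis to the ester (Z) and the hydroxymethyl group trans to it, the geometry the target needs.

Step 12
Reactants: 15 methyl (1R,2S,4aR,8aS)-1-ethenyl-5,5,8a-trimethyl-1,2,4a,5,6,7,8,8a-octahydronaphthalene-2-carboxylate; 17 methyl (Z)-4-hydroxy-3-iodobut-2-enoate (1.2 equiv)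
Product: 19 methyl (1R,2S,4aR,8aS)-1-[(3E)-3-(hydroxymethyl)-5-methoxy-5-oxopent-3-en-1-yl]-5,5,8a-trimethyl-1,2,4a,5,6,7,8,8a-octahydronaphthalene-2-carboxylate, via B-alkyl-9-BBN borane 18 (not isolated)
Conditions: 9-BBN dimer (0.6 equiv), THF, 0 °C to rt; then 17, PdCl2(dppf) (5 mol %), AsPh3 (5 mol %), K3PO4 (3 M aq, 3 equiv), DMF, rt
Reagents that add atoms: none
Why: Anti-Markovnikov hydroboration by 9-BBN should take the terminal vinyl group and leave the ring alkene, and the B-alkyl Suzuki–Miyaura coupling joins C12 to C13 with retention of the alkene geometry.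

Step 13
Reactants: 19 methyl (1R,2S,4aR,8aS)-1-[(3E)-3-(hydroxymethyl)-5-methoxy-5-oxopent-3-en-1-yl]-5,5,8a-trimethyl-1,2,4a,5,6,7,8,8a-octahydronaphthalene-2-carboxylate
Product: 20 methyl (1R,2S,4aR,8aS)-1-[(3E)-3-(acetoxymethyl)-5-methoxy-5-oxopent-3-en-1-yl]-5,5,8a-trimethyl-1,2,4a,5,6,7,8,8a-octahydronaphthalene-2-carboxylate (CNP0190145.1)
Conditions: Ac2O (1.5 equiv), pyridine (3 equiv), DMAP (5 mol %), CH2Cl2, 0 °C
Reagents that add atoms: acetic anhydride, CC(=O)OC(C)=O
Why: Acylation of the primary allylic alcohol under mild amine catalysis should not disturb the β,γ-unsaturated ester.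

**Compound list**

1 | (E)-pent-3-en-2-one | C/C=C/C(C)=O | starting material
2 | triisopropyl{[(3E)-penta-1,3-dien-2-yl]oxy}silane | C=C(O[Si](C(C)C)(C(C)C)C(C)C)/C=C/C | intermediate
3 | methyl (E)-4-oxobut-2-enoate | COC(=O)/C=C/C=O | starting material
4 | methyl (1S,5S,6S)-6-formyl-5-methyl-3-[(triisopropylsilyl)oxy]cyclohex-3-ene-1-carboxylate | O=C[C@@H]1[C@@H](C(=O)OC)CC(O[Si](C(C)C)(C(C)C)C(C)C)=C[C@@H]1C | intermediate
5 | methyl (1S,5R,6S)-6-ethenyl-5-methyl-3-[(triisopropylsilyl)oxy]cyclohex-3-ene-1-carboxylate | C=C[C@@H]1[C@@H](C(=O)OC)CC(O[Si](C(C)C)(C(C)C)C(C)C)=C[C@@H]1C | intermediate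
6 | methyl (1S,2R)-2-ethenyl-3-methyl-5-oxocyclohex-3-ene-1-carboxylate | C=C[C@@H]1[C@@H](C(=O)OC)CC(=O)C=C1C | intermediate
7 | mesityl oxide (4-methylpent-3-en-2-one) | CC(C)=CC(C)=O | starting material
8 | tert-butyl(dimethyl)[(4-methylpenta-1,3-dien-2-yl)oxy]silane | C=C(O[Si](C)(C)C(C)(C)C)C=C(C)C | intermediate
9 | methyl (1R,2S,4aS,8aS)-7-[(tert-butyldimethylsilyl)oxy]-1-ethenyl-5,5,8a-trimethyl-4-oxo-1,2,3,4,4a,5,8,8a-octahydronaphthalene-2-carboxylate (cis-fused silyl enol ether cycloadduct) | C=C[C@@H]1[C@@H](C(=O)OC)CC(=O)[C@H]2C(C)(C)C=C(O[Si](C)(C)C(C)(C)C)C[C@@]12C | intermediate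
10 | methyl (1R,2S,4aS,8aS)-1-ethenyl-5,5,8a-trimethyl-4,7-dioxodecahydronaphthalene-2-carboxylate (cis-fused) | C=C[C@@H]1[C@@H](C(=O)OC)CC(=O)[C@H]2C(C)(C)CC(=O)C[C@@]12C | intermediate
11 | 7-(4-methylbenzenesulfonylhydrazone) of 10 (hydrazone at labdane C2) | C=C[C@@H]1[C@@H](C(=O)OC)CC(=O)[C@H]2C(C)(C)CC(=NNS(=O)(=O)c3ccc(C)cc3)C[C@@]12C | intermediate
12 | methyl (1R,2S,4aS,8aS)-1-ethenyl-5,5,8a-trimethyl-4-oxodecahydronaphthalene-2-carboxylate (cis-fused) | C=C[C@@H]1[C@@H](C(=O)OC)CC(=O)[C@H]2C(C)(C)CCC[C@@]12C | intermediate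
13 | methyl (1R,2S,4aR,8aS)-1-ethenyl-5,5,8a-trimethyl-4-oxodecahydronaphthalene-2-carboxylate (trans-fused) | C=C[C@@H]1[C@@H](C(=O)OC)CC(=O)[C@@H]2C(C)(C)CCC[C@@]12C | intermediate
14 | methyl (1R,2R,4aR,8aS)-1-ethenyl-5,5,8a-trimethyl-4-{[(trifluoromethyl)sulfonyl]oxy}-1,2,4a,5,6,7,8,8a-octahydronaphthalene-2-carboxylate | C=C[C@@H]1[C@@H](C(=O)OC)C=C(OS(=O)(=O)C(F)(F)F)[C@@H]2C(C)(C)CCC[C@@]12C | intermediate
15 | methyl (1R,2S,4aR,8aS)-1-ethenyl-5,5,8a-trimethyl-1,2,4a,5,6,7,8,8a-octahydronaphthalene-2-carboxylate | C=C[C@@H]1[C@@H](C(=O)OC)C=C[C@@H]2C(C)(C)CCC[C@@]12C | intermediate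
16 | methyl 4-hydroxybut-2-ynoate | COC(=O)C#CCO | starting material
17 | methyl (Z)-4-hydroxy-3-iodobut-2-enoate | COC(=O)/C=C(\I)CO | intermediate
18 | 9-{2-[(1R,2S,4aR,8aS)-2-(methoxycarbonyl)-5,5,8a-trimethyl-1,2,4a,5,6,7,8,8a-octahydronaphthalen-1-yl]ethyl}-9-borabicyclo[3.3.1]nonane | C1CCC2CCCC1B2CC[C@@H]3[C@@H](C(=O)OC)C=C[C@@H]4C(C)(C)CCC[C@@]34C | intermediate
19 | methyl (1R,2S,4aR,8aS)-1-[(3E)-3-(hydroxymethyl)-5-methoxy-5-oxopent-3-en-1-yl]-5,5,8a-trimethyl-1,2,4a,5,6,7,8,8a-octahydronaphthalene-2-carboxylate | COC(=O)/C=C(\CC[C@@H]1[C@@H](C(=O)OC)C=C[C@@H]2C(C)(C)CCC[C@@]12C)CO | intermediate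
20 | methyl (1R,2S,4aR,8aS)-1-[(3E)-3-(acetoxymethyl)-5-methoxy-5-oxopent-3-en-1-yl]-5,5,8a-trimethyl-1,2,4a,5,6,7,8,8a-octahydronaphthalene-2-carboxylate | COC(=O)/C=C(\CC[C@@H]1[C@@H](C(=O)OC)C=C[C@@H]2C(C)(C)CCC[C@@]12C)COC(C)=O | target

**Step count.** Total: 13 steps. Longest linear sequence: 11 steps (1, 2, 3, 4, 6, 7, 8, 9, 10, 12, 13).

**Steps most likely to fail**

Step 6 (key cycloaddition). The hindered diene may be protodesilylated or may add to the carbonyl carbon before the second bond forms. The ester at C8, which sits on the attacked face when the vinyl group is pseudo-axial, may also erode face selectivity at C10. The fallback sets out from 6 and returns at 12, making the two bonds in separate operations. Copper-catalysed conjugate addition of (4-methylpent-3-en-1-yl)magnesium bromide (CuBr·SMe2 10 mol %, Me3SiCl, THF, −78 °C) forms C1–C10 anti to the vinyl group and gives the silyl enol ether methyl (1S,5S,6R)-6-ethenyl-5-methyl-5-(4-methylpent-3-en-1-yl)-3-[(trimethylsilyl)oxy]cyclohex-3-ene-1-carboxylate F1. A Brønsted-acid-initiated cation–olefin cyclisation terminated by the enol silane (TfOH 10 mol %, CH2Cl2, −78 °C) then closes C4–C5 through the C4 tertiary cation. This gives ketone 12, with any 13 formed carried along, since step 8 converges both; no C2 oxygen is introduced, so step 7 is bypassed.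

Step 2 (enantioselective cycloaddition). The catalyst may bind the ester instead of the formyl group, with loss of regio- and enantiocontrol, or the sense of induction may be opposite to the model. The fallback sets out from 2 and 3 and returns at 4, and replaces Lewis-acid activation by covalent iminium-ion catalysis. With (S)-2-[diphenyl(trimethylsilyloxy)methyl]pyrrolidine (20 mol %) and CF3CO2H (20 mol %) in toluene at −20 °C, the aldehyde alone is activated as its E-iminium ion. The bulky substituent of the pyrrolidine blocks one face, so the diene CH2 terminus should add to the ester-bearing carbon from the open face and give the same (1S) adduct 4 after ring closure and hydrolysis of the iminium ion.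

Step 7 (removal of the C2 oxygen). Discrimination between the two ketones in the condensation may be incomplete, or the borane may attack the hindered C6 ketone or the vinyl group. The fallback sets out from 10 and returns at 12. Acid-catalysed, reversible thioketalisation (ethane-1,2-dithiol 1.1 equiv, BF3·OEt2, CH2Cl2, 0 °C) selects the unhindered ketone under thermodynamic control and gives the dithiolane methyl (1'R,2'S,4a'S,8a'S)-1'-ethenyl-5',5',8a'-trimethyl-4'-oxooctahydro-1'H-spiro[1,3-dithiolane-2,7'-naphthalene]-2'-carboxylate F2. Radical desulfurisation (Bu3SnH 4 equiv, AIBN, toluene, 100 °C) then gives 12 without any hydride or borane reagent.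

Further compounds
F1 | step 6 | methyl (1S,5S,6R)-6-ethenyl-5-methyl-5-(4-methylpent-3-en-1-yl)-3-[(trimethylsilyl)oxy]cyclohex-3-ene-1-carboxylate | C=C[C@@H]1[C@@H](C(=O)OC)CC(O[Si](C)(C)C)=C[C@@]1(C)CCC=C(C)C
F0 | step 2 | none | none
F2 | step 7 | methyl (1'R,2'S,4a'S,8a'S)-1'-ethenyl-5',5',8a'-trimethyl-4'-oxooctahydro-1'H-spiro[1,3-dithiolane-2,7'-naphthalene]-2'-carboxylate | C=C[C@@H]1[C@@H](C(=O)OC)CC(=O)[C@H]2C(C)(C)CC3(SCCS3)C[C@@]12C
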